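The runs are simulated from invented constants, noise included.

Among the candidate steps, J comes from X + G -> X + J, so I follow the rate of J and, with it, the chance that one G survives that step.

the same everywhere: Q 3.1 µM
- alder: E 4 mM; X 2 µM; temperature 90 °C; run made earlier
- summer: E 2.0 mM; X 2.0 µM; temperature 105 °C; time 6.0 min
- dusk: E 2.0 mM; X 2.0 µM; temperature 90 °C; time 10 min

alder run (percent of the E charged)

| time / min | G / % | J / % | E / % |
|---|---|---|---|
| 0.250 | 47.7 | 0.5 | 51.1 |
| 0.500 | 70.9 | 2.3 | 26.4 |
| 1.33 | 87.2 | 9.5 | 3.4 |
| 3.00 | 74.4 | 26.2 | 0.1 |

(scatter of a reading: 0.5 percentage points)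

- the flask that ends with the higher amount of G, in percent of the E charged, or "neither" when 2 percentage points or less lies between them (summer / dusk / neither)
- final G, as a percentage of the E charged, in summer
- final G, as a percentage of the E charged, in dusk

- the earlier runs were read with a standard deviation of 0.5 percentage points
- candidate steps: X + G -> X + J; X + Q <-> Z; E -> G
- the earlier runs do not show what temperature does; that part of a forecast is a guess

In alder, E falls from 51.1% to 26.4% in 0.250 min, which gives a first-order constant of 2.64 min⁻¹. A molecule therefore waits about 0.379 min as E.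

Later in alder, J gains 17 percentage points in 1.67 min while G stands near 80.8%, so

k = gain of J / (mean G × time) = 0.124 min⁻¹

I call this the drain constant: the chance per minute that one G becomes J. It is a pseudo-first-order constant for as long as free X holds steady.

X and Q are charged in dusk as in alder, and I assume first order in c_G, so in my reckoning the percentages carry over to 2.0 mM. I treat the whole charge as G from 0.379 min onward, so my estimated rate of J in dusk starts at 0.124 min⁻¹ times the charge. In this estimate it then falls with c_G, by a factor of 2 every 5.60 min. The accumulated slowing is also the share of G that survives: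

dusk: exp(−k(t − wait)) = 30.4%

The runs do not show temperature, so for summer I guess a factor of 2 on k and keep the wait:

summer: exp(−2k(t − wait)) = 24.9%

By my reckoning, dusk ends 5.5 points higher, which is beyond the margin of 2 points.

The forecast gives 17% for summer and 29% for dusk, “so dusk probably ends higher”; both numbers lie below mine.

Dusk ends with 32.9% of G and summer with 21.5%, so the answer is dusk. In dusk, free X stands at 48.2% of the catalyst charged at 5.00 min and at 48.2% at 10.0 min, with Z at 51.8% of the catalyst charged.

    X + G → X + J (k = 2000 M⁻¹ s⁻¹, Ea = 50.0 kJ mol⁻¹)
    X + Q ⇌ Z, settled at all times (K = 5.20 × 10⁵ M⁻¹, ΔH = −31.0 kJ mol⁻¹)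
    E → G (k = 0.0440 s⁻¹, Ea = 90.0 kJ mol⁻¹)
    (constants at 90 °C)

For the dusk flask read at 4.0 min, the drain constant gives

exp(−k(t − wait)) = 63.8%

That flask holds 65.8% of G.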